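## Structural features

The target (16) is an open-chain hexamer of oxygenated benzene rings A–F joined by five diaryl ether bridges and carrying fifteen free phenolic hydroxyls. It has no fused ring, no sp3 carbon and no stereocentre, and the ether axes rotate freely, so no stereochemical relationship has to be set. Ring A is a 2,4,6-trihydroxyphenyl end group and ring F a 3,4,5-trihydroxyphenyl end group. Rings B, D and E are 3,5-dihydroxy-1,4-phenylene units: the oxygen lying between the two hydroxyls (on C4) leads forward to ring C, E and F respectively, and the unflanked oxygen (on C1) leads back to ring A, C and D. Ring C is the only pentaoxygenated ring, with the ring B oxygen on C1, the ring D oxygen on the adjacent C2, hydroxyls on C3, C4 and C5 and a single hydrogen on C6. The free polyphenol, above all the vicinal triols of rings C and F, is oxidised by air under basic conditions, so the hydroxyls must stay masked until the last step; the diaryl ethers themselves are robust. The real difficulty is forming five ether bonds between electron-rich rings at carbons mostly flanked by two oxygen substituents, and telling twenty oxygens apart, with the two adjacent ether bonds of ring C the most crowded. The key step uses the fact that the hydroxyls on ring A C4, ring C C4 and ring F C4 each lie para to an ether carbon of the same ring (ring A C1, ring C C1, ring F C1). Each of these oxygens can therefore first be a formyl group that activates the para carbon for ether formation.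

## Logic of the disconnections

16 to 15: the twelve O–CH3 bonds are restored, so that every hydroxyl except three is a methyl ether. Methyl is the one protecting group that all the building blocks already carry, and it makes the intermediates stable and chromatographable. The forward step must cleave twelve alkyl aryl ethers exhaustively without touching the five diaryl ethers and must deliver an air-sensitive product.

15 to 13 (through 14): the three aryl C–O bonds at ring A C4, ring C C4 and ring F C4 are traced back to three aryl–CHO bonds. These oxygens are the ones para to ether carbons, so the formyl groups that precede them are what makes those ether bonds accessible by addition–elimination. Three of the fifteen oxygens then need no differentiated protection, and the rings become simple benzaldehydes. The forward step needs aryl migration to win over hydride migration at all three sites and needs the peracid to leave six electron-rich rings alone.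

13 to 6 and 12: the ring C C2–O bond is cut, the oxygen staying on ring D. It is the one ether carbon of the aldehyde rings that lies meta to a formyl group and cannot be reached by addition–elimination, so it is reserved for a copper-mediated coupling and placed at the centre, where it joins two trimers of equal size. The forward step must couple an iodide flanked by a methoxy and an aryloxy group with an unhindered phenol in the presence of three aldehydes.

6 to 5 and 2: the ring C C1–O bond is cut, the oxygen staying on ring B. This carbon is para to the formyl group, so fluoride displacement is possible. Ring C becomes a monomer. The hindered phenoxide must displace fluoride only and leave the neighbouring iodide in place.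

2 to 1: the C–I bond is cut. The two free positions of 1 are equivalent and both activated by two methoxy groups, so no regiocontrol is needed. The forward step must stop at mono-iodination and avoid attack at the formyl-bearing carbon.

5 to 3 and 4: the ring A C1–O bond is cut, the oxygen staying on ring B. The carbon is para to the formyl group of 4, and the ring B oxygen used is the unflanked one. Two commercial compounds are joined without a protecting group. The forward step must arylate only the less hindered, more acidic hydroxyl of 3 and must exclude oxygen.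

12 to 11: a benzyl ether is restored on the unflanked oxygen of ring D. This oxygen has to stay silent while the other oxygens of the arm act as nucleophiles. The forward step must remove the benzyl group without reducing the ring F aldehyde.

11 to 10 and 1: the ring F C1–O bond is cut, again para to a formyl group. The forward step is a fluoride displacement by a phenoxide flanked by two methoxy groups.

10 to 8 (through 9): the ring E C4–O bond is traced back to a formyl group. The same double use of the formyl group is made at the dimer stage: it first activates ring E C1 and then becomes the phenol that attacks ring F. This oxidation must be run while 8 holds only one aldehyde, which fixes its place in the sequence.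

8 to 7 and 1: the ring E C1–O bond is cut, para to the formyl group of 1. The nucleophile is the flanked hydroxyl of 7.

7 to 3: the benzyl ether on the unflanked oxygen is removed. The forward step must alkylate one of two hydroxyls selectively.

## Other disconnections considered

Alternative 1: Ring C is made from a four-membered ring instead of an aromatic building block. The cut is the ring C C5–C6 bond; the cyclobutenone A1 would itself come from adding a metalated aryl vinyl ether of the AB unit to a squaric ester and silylating. In the forward step, heating A1 should open the cyclobutenone with the silyloxy group turning outward, the ketene carbon should close onto the vinyl CH2 in a 6π electrocyclisation, and tautomerisation should give the phenol A2.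
- In favour: all five oxygens of ring C are placed by construction and are chemically distinct in A2 (aryl ether on C1, silyl ether on C2, methyl ethers on C3 and C4, free hydroxyl on C5). The crowded ring B–O–C1 bond is made as a vinyl ether before any congestion exists. Ring C needs neither halogenation nor a peracid. On these points of structure the alternative is the better plan.
- Against: the ring C C2–O–ring D bond is not solved. After desilylation a phenol flanked by a methoxy and an aryloxy group would have to be arylated by an unactivated, electron-rich ring D halide, which is at best the equal of step 9 with the hindrance moved to the other partner. The vinyl ether of the hindered AB phenol and its α-metalation, in competition with ortho-metalation beside many methoxy groups, add uncertain steps. The C5 hydroxyl must be methylated, and ring A would have to be attached as a trimethoxyphenyl ring without activation.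
- Comparison: the thermal pericyclic cascade is mechanistically cleaner than an oxidation next to electron-rich arenes, a point on which it is better. In step economy it is worse, with about six operations for ring C against three (steps 1, 3 and 9).

Alternative 2: Ring A is built last from acyclic carbon. The cut is the pair of C–C bonds between the two methylene carbons of A4 and the two ester carbonyls of the aryloxymalonate A3. In the forward step an alkoxide base should bring about an intermolecular and then an intramolecular Claisen condensation, and the resulting cyclohexanetrione should enolise to the triol diester A5.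
- In favour: ring A arrives with three free oxygens and no protecting group, and its symmetry removes any regiochemical question. A4 is cheap, and the two ester groups of A5 should be lost easily by saponification and decarboxylation. No peracid is needed for ring A, the weakest site of the chosen triple oxidation; on this point the alternative is better.
- Against: A3 presupposes the complete methylated BCDEF pentamer with one free ring B hydroxyl for alkylation by a halomalonate. The least certain bond formation (self-condensation of A4, retro-Claisen cleavage, a crowded α-aryloxymalonate) is then run last on the most valuable intermediate, and the route becomes linear. Nothing is gained for rings C and F, which are permethylated in A3 and would have to be joined without formyl activation, by several copper couplings instead of one.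
- Comparison: the two plans are equal in needing a final global demethylation. Carbanion chemistry avoids oxidants, but ring A would cost at least four operations (alkylation, condensation, saponification, decarboxylation) against one (step 2).

Alternative 3: Ring C is introduced as an aryne. The cut takes the ring B O–ring C C1 bond and the ring C C2–I bond in one operation. In the forward step fluoride should release the aryne A8 from the silyl triflate A7. The phenoxide of A6 should add at C1, the terminus remote from the C3 methoxy group, so that the charge develops on C2 beside that inductively stabilising substituent. The aryl anion should then take iodine from A9 to give A10.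
- In favour: the hindered ether bond is made under mild, transition-metal-free conditions without an activating group, and the iodide for the next coupling is installed at the same time. Ring C is already at the trimethoxy level and needs no oxidation. A10 is the counterpart of 6 with methoxy in place of formyl, so the coupling with the DEF phenol at an iodide flanked by two oxygens is the same problem as step 9. The plans are equal on that decisive point; A10 is slightly worse electronically (no meta-formyl group) and slightly better in chemoselectivity (no aldehydes).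
- Against: A7 would take several steps from the corresponding phenol (ortho-bromination, silylation with migration, triflation) against the one-step iodination of 1. The aryl anion may be protonated before iodine transfer, and a phenoxide flanked by two methoxy groups is a slow aryne trap. A6 already contains the ring A–O–ring B bond, which needs an unactivated etherification or the formyl and Dakin sequence of the chosen plan followed by methylation.
- Comparison: the regiochemistry rests on aryne polarisation, normally reliable for 3-alkoxyarynes, against the positional certainty of displacement para to a formyl group. Two bonds in one step is better for that operation, but the precursor synthesis makes the overall count equal or longer.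

Key step: step 10

Remarks on the chemistry:
- Numbering: every ring is numbered from an ether carbon. Ring A C1 bears the ring B oxygen, so the hydroxyl para to it is C4; these atoms are C2 and C5 if ring A is numbered as a 2-aryloxybenzene-1,3,5-triol. Ring C C1 bears the ring B oxygen and C2 the ring D oxygen; ring F C1 bears the ring E oxygen.
- Corrections to the plan: ring C C2 is meta to the formyl group and cannot be etherified by addition–elimination, so the ring C block carries iodine there and the bond is made by copper catalysis (step 9). The bromide of 4 is a poor leaving group for uncatalysed displacement, so step 2 is copper-catalysed as well.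
- Assumption: 1, 3 and 4 are taken as commercially available.

## Route

Step 1
Reactants: 1 4-fluoro-2,6-dimethoxybenzaldehyde
Product: 2 4-fluoro-3-iodo-2,6-dimethoxybenzaldehyde
Conditions: NIS (1.05 equiv), TFA (cat.), MeCN, rt to 40 °C
Reagents that add atoms: N-iodosuccinimide, O=C1CCC(=O)N1I
Why: Electrophilic aromatic iodination; C3 and C5 are equivalent, each ortho to one methoxy and para to the other, and the first iodine deactivates the ring, so limiting NIS should give the mono-iodide.

Step 2
Reactants: 3 2,6-dimethoxybenzene-1,4-diol (2,6-dimethoxyhydroquinone); 4 4-bromo-3,5-dimethoxybenzaldehyde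
Product: 5 4-(4-hydroxy-3,5-dimethoxyphenoxy)-3,5-dimethoxybenzaldehyde
Conditions: 3 (2 equiv), CuI (10 mol%), picolinic acid (20 mol%), K3PO4, degassed DMSO, 90 °C, Ar
Reagents that add atoms: none
Why: Ullmann-type copper-catalysed O-arylation of a bromide that is also activated by its para-formyl group; the C4 hydroxyl of 3 is the more acidic and unhindered one, and arylation at the flanked hydroxyl would give an ether with four ortho substituents, so mono-arylation at C4–OH is expected.

Step 3
Reactants: 5 4-(4-hydroxy-3,5-dimethoxyphenoxy)-3,5-dimethoxybenzaldehyde; 2 4-fluoro-3-iodo-2,6-dimethoxybenzaldehyde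
Product: 6 4-[4-(4-formyl-2,6-dimethoxyphenoxy)-2,6-dimethoxyphenoxy]-3-iodo-2,6-dimethoxybenzaldehyde
Conditions: Cs2CO3, DMSO, 90 °C, Ar
Reagents that add atoms: none
Why: Nucleophilic aromatic substitution through a Meisenheimer adduct stabilised by the para-formyl group; fluoride is the only good leaving group at an activated position, while the iodide is meta to the formyl group and should stay.

Step 4
Reactants: 3 2,6-dimethoxybenzene-1,4-diol
Product: 7 4-(benzyloxy)-2,6-dimethoxyphenol
Conditions: BnBr (1.0 equiv), K2CO3 (1.0 equiv), degassed acetone, rt to 40 °C, Ar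
Reagents that add atoms: benzyl bromide, BrCc1ccccc1
Why: Williamson etherification; with one equivalent of weak base the mono-anion sits mainly on the more acidic C4 oxygen (two meta methoxy groups), which is also the unhindered one, so the benzyl group should go there.

Step 5
Reactants: 7 4-(benzyloxy)-2,6-dimethoxyphenol; 1 4-fluoro-2,6-dimethoxybenzaldehyde
Product: 8 4-[4-(benzyloxy)-2,6-dimethoxyphenoxy]-2,6-dimethoxybenzaldehyde
Conditions: Cs2CO3, DMSO, 100 °C, Ar
Reagents that add atoms: none
Why: Nucleophilic aromatic substitution of fluoride para to the formyl group by the flanked phenoxide; the benzyl ether is inert to base.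

Step 6
Reactants: 8 4-[4-(benzyloxy)-2,6-dimethoxyphenoxy]-2,6-dimethoxybenzaldehyde
Product: 10 4-[4-(benzyloxy)-2,6-dimethoxyphenoxy]-2,6-dimethoxyphenol, via aryl formate 9 (not isolated)
Conditions: mCPBA (1.3 equiv), CH2Cl2, 0 °C to rt; aq. Na2S2O3; then K2CO3 (cat.), MeOH, rt, Ar
Reagents that add atoms: mCPBA (3-chloroperoxybenzoic acid), O=C(OO)c1cccc(Cl)c1
Why: Dakin-type Baeyer–Villiger oxidation; two ortho methoxy groups and a para aryloxy group make aryl migration fast, and this is the only aldehyde present, so the new ring E phenol is formed unambiguously.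

Step 7
Reactants: 10 4-[4-(benzyloxy)-2,6-dimethoxyphenoxy]-2,6-dimethoxyphenol; 1 4-fluoro-2,6-dimethoxybenzaldehyde
Product: 11 4-{4-[4-(benzyloxy)-2,6-dimethoxyphenoxy]-2,6-dimethoxyphenoxy}-2,6-dimethoxybenzaldehyde
Conditions: Cs2CO3, DMSO, 100 °C, Ar
Reagents that add atoms: none
Why: Second nucleophilic aromatic substitution of the same fluoroaldehyde, now by the ring E phenoxide, as in step 5.

Step 8
Reactants: 11 4-{4-[4-(benzyloxy)-2,6-dimethoxyphenoxy]-2,6-dimethoxyphenoxy}-2,6-dimethoxybenzaldehyde
Product: 12 4-[4-(4-hydroxy-2,6-dimethoxyphenoxy)-2,6-dimethoxyphenoxy]-2,6-dimethoxybenzaldehyde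
Conditions: H2 (1 atm), 10% Pd/C, EtOAc, rt, stopped at full conversion
Reagents that add atoms: none
Why: Hydrogenolysis of the benzyl aryl ether; the aldehyde is flanked by two methoxy groups and electron-rich, so it should be reduced much more slowly in a neutral aprotic solvent, and neutral conditions avoid the acid-promoted condensation of aldehydes with such electron-rich rings.

Step 9
Reactants: 6 4-[4-(4-formyl-2,6-dimethoxyphenoxy)-2,6-dimethoxyphenoxy]-3-iodo-2,6-dimethoxybenzaldehyde; 12 4-[4-(4-hydroxy-2,6-dimethoxyphenoxy)-2,6-dimethoxyphenoxy]-2,6-dimethoxybenzaldehyde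
Product: 13 4-[4-(4-formyl-2,6-dimethoxyphenoxy)-2,6-dimethoxyphenoxy]-3-{4-[4-(4-formyl-3,5-dimethoxyphenoxy)-3,5-dimethoxyphenoxy]-3,5-dimethoxyphenoxy}-2,6-dimethoxybenzaldehyde
Conditions: CuI (20 mol%), picolinic acid (40 mol%), K3PO4, DMSO, 100 °C, Ar
Reagents that add atoms: none
Why: Ullmann-type copper-catalysed diaryl ether synthesis; the iodide and a chelating ligand are chosen because the carbon is flanked by two oxygen substituents, the phenol partner is unhindered, and aldehydes are tolerated by the weak anhydrous base.

Step 10
Reactants: 13 4-[4-(4-formyl-2,6-dimethoxyphenoxy)-2,6-dimethoxyphenoxy]-3-{4-[4-(4-formyl-3,5-dimethoxyphenoxy)-3,5-dimethoxyphenoxy]-3,5-dimethoxyphenoxy}-2,6-dimethoxybenzaldehyde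
Product: 15 4-[4-(4-hydroxy-2,6-dimethoxyphenoxy)-2,6-dimethoxyphenoxy]-3-{4-[4-(4-hydroxy-3,5-dimethoxyphenoxy)-3,5-dimethoxyphenoxy]-3,5-dimethoxyphenoxy}-2,6-dimethoxyphenol, via hexamer tris-formate 14 (not isolated)
Conditions: mCPBA (4.5 equiv), CH2Cl2, 0 °C to rt; aq. Na2S2O3; then K2CO3 (cat.), MeOH, rt, Ar; work-up at pH 4
Reagents that add atoms: mCPBA (3-chloroperoxybenzoic acid), O=C(OO)c1cccc(Cl)c1
Why: Dakin-type Baeyer–Villiger oxidation run on three aldehydes at once: the peracid adds to each formyl group to give a Criegee adduct, the aryl group migrates to oxygen with loss of 3-chlorobenzoate, and the three aryl formates of 14 are methanolysed, so C–O bonds at ring A C4, ring C C4 and ring F C4 replace three C–C bonds. The closest known reaction is the peracid conversion of ortho- and para-alkoxybenzaldehydes into phenols through their formates, established for 2,6-dimethoxy- and 3,4,5-trialkoxybenzaldehydes; the only extension is three aldehydes in one molecule. No ring is closed and no stereocentre is formed. The selectivity needed is aryl over hydride migration at each site: on rings C and F the formyl group lies between two methoxy groups and para to an aryloxy group, so the migrating carbon is strongly electron-rich, whereas ring A has only the para aryloxy donor and is the slowest site, hence the excess of peracid and the unbuffered, mildly acidic medium. The step also needs the peracid to spare the six electron-rich rings, which should hold because carbonyl addition is far faster than arene oxidation at 0 °C. The new oxygens stay masked as formates until the peracid has been destroyed, so the oxidation-prone phenols, above all the one on pentaoxygenated ring C, never meet the oxidant.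

Step 11
Reactants: 15 4-[4-(4-hydroxy-2,6-dimethoxyphenoxy)-2,6-dimethoxyphenoxy]-3-{4-[4-(4-hydroxy-3,5-dimethoxyphenoxy)-3,5-dimethoxyphenoxy]-3,5-dimethoxyphenoxy}-2,6-dimethoxyphenol
Product: 16 5-[4-(2,4,6-trihydroxyphenoxy)-2,6-dihydroxyphenoxy]-4-{4-[4-(3,4,5-trihydroxyphenoxy)-3,5-dihydroxyphenoxy]-3,5-dihydroxyphenoxy}benzene-1,2,3-triol (target CNP0270681.0)
Conditions: BBr3 (30 equiv), CH2Cl2, −78 °C to rt, Ar; MeOH then degassed H2O; Sephadex LH-20 under Ar
Reagents that add atoms: none
Why: Lewis-acid-mediated cleavage of the twelve methyl aryl ethers (bromide attacks the methyl group of the boron-complexed ether); diaryl ethers have no alkyl carbon to attack and should survive, and the product is handled under inert gas because of its oxidation sensitivity.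

## Compound list

1 | 4-fluoro-2,6-dimethoxybenzaldehyde | COc1cc(F)cc(OC)c1C=O | starting material
2 | 4-fluoro-3-iodo-2,6-dimethoxybenzaldehyde | O=Cc1c(OC)c(I)c(F)cc1OC | intermediate
3 | 2,6-dimethoxybenzene-1,4-diol (2,6-dimethoxyhydroquinone) | COc1cc(O)cc(OC)c1O | starting material
4 | 4-bromo-3,5-dimethoxybenzaldehyde | COc1cc(C=O)cc(OC)c1Br | starting material
5 | 4-(4-hydroxy-3,5-dimethoxyphenoxy)-3,5-dimethoxybenzaldehyde | O=Cc1cc(OC)c(Oc2cc(OC)c(O)c(OC)c2)c(OC)c1 | intermediate
6 | 4-[4-(4-formyl-2,6-dimethoxyphenoxy)-2,6-dimethoxyphenoxy]-3-iodo-2,6-dimethoxybenzaldehyde | O=Cc1cc(OC)c(Oc2cc(OC)c(Oc3cc(OC)c(C=O)c(OC)c3I)c(OC)c2)c(OC)c1 | intermediate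
7 | 4-(benzyloxy)-2,6-dimethoxyphenol | COc1cc(OCc2ccccc2)cc(OC)c1O | intermediate
8 | 4-[4-(benzyloxy)-2,6-dimethoxyphenoxy]-2,6-dimethoxybenzaldehyde | O=Cc1c(OC)cc(Oc2c(OC)cc(OCc3ccccc3)cc2OC)cc1OC | intermediate
9 | 4-[4-(benzyloxy)-2,6-dimethoxyphenoxy]-2,6-dimethoxyphenyl formate (not isolated) | O=COc1c(OC)cc(Oc2c(OC)cc(OCc3ccccc3)cc2OC)cc1OC | intermediate
10 | 4-[4-(benzyloxy)-2,6-dimethoxyphenoxy]-2,6-dimethoxyphenol | Oc1c(OC)cc(Oc2c(OC)cc(OCc3ccccc3)cc2OC)cc1OC | intermediate
11 | 4-{4-[4-(benzyloxy)-2,6-dimethoxyphenoxy]-2,6-dimethoxyphenoxy}-2,6-dimethoxybenzaldehyde | O=Cc1c(OC)cc(Oc2c(OC)cc(Oc3c(OC)cc(OCc4ccccc4)cc3OC)cc2OC)cc1OC | intermediate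
12 | 4-[4-(4-hydroxy-2,6-dimethoxyphenoxy)-2,6-dimethoxyphenoxy]-2,6-dimethoxybenzaldehyde | O=Cc1c(OC)cc(Oc2c(OC)cc(Oc3c(OC)cc(O)cc3OC)cc2OC)cc1OC | intermediate
13 | 4-[4-(4-formyl-2,6-dimethoxyphenoxy)-2,6-dimethoxyphenoxy]-3-{4-[4-(4-formyl-3,5-dimethoxyphenoxy)-3,5-dimethoxyphenoxy]-3,5-dimethoxyphenoxy}-2,6-dimethoxybenzaldehyde (methylated hexamer trialdehyde) | O=Cc1cc(OC)c(Oc2cc(OC)c(Oc3cc(OC)c(C=O)c(OC)c3Oc3cc(OC)c(Oc4cc(OC)c(Oc5cc(OC)c(C=O)c(OC)c5)c(OC)c4)c(OC)c3)c(OC)c2)c(OC)c1 | intermediate
14 | 4-[4-(4-formyloxy-2,6-dimethoxyphenoxy)-2,6-dimethoxyphenoxy]-3-{4-[4-(4-formyloxy-3,5-dimethoxyphenoxy)-3,5-dimethoxyphenoxy]-3,5-dimethoxyphenoxy}-2,6-dimethoxyphenyl formate (hexamer tris-formate, not isolated) | O=COc1cc(OC)c(Oc2cc(OC)c(Oc3cc(OC)c(OC=O)c(OC)c3Oc3cc(OC)c(Oc4cc(OC)c(Oc5cc(OC)c(OC=O)c(OC)c5)c(OC)c4)c(OC)c3)c(OC)c2)c(OC)c1 | intermediate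
15 | 4-[4-(4-hydroxy-2,6-dimethoxyphenoxy)-2,6-dimethoxyphenoxy]-3-{4-[4-(4-hydroxy-3,5-dimethoxyphenoxy)-3,5-dimethoxyphenoxy]-3,5-dimethoxyphenoxy}-2,6-dimethoxyphenol (methylated hexamer triol) | Oc1cc(OC)c(Oc2cc(OC)c(Oc3cc(OC)c(O)c(OC)c3Oc3cc(OC)c(Oc4cc(OC)c(Oc5cc(OC)c(O)c(OC)c5)c(OC)c4)c(OC)c3)c(OC)c2)c(OC)c1 | intermediate
16 | 5-[4-(2,4,6-trihydroxyphenoxy)-2,6-dihydroxyphenoxy]-4-{4-[4-(3,4,5-trihydroxyphenoxy)-3,5-dihydroxyphenoxy]-3,5-dihydroxyphenoxy}benzene-1,2,3-triol (CNP0270681.0) | Oc1cc(O)c(Oc2cc(O)c(Oc3cc(O)c(O)c(O)c3Oc3cc(O)c(Oc4cc(O)c(Oc5cc(O)c(O)c(O)c5)c(O)c4)c(O)c3)c(O)c2)c(O)c1 | target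

## Step count and least certain steps

Total step count: 11. Longest linear sequence: 8 steps (steps 4 to 11, from 3 to 16); the ABC arm (steps 1 to 3) converges at step 9.

Step 10 (key step). The most likely failure is hydride migration in place of aryl migration at the ring A aldehyde, which has no ortho alkoxy group and whose para aryloxy donor is twisted by two flanking methoxy groups. Forcing that slow site with more peracid risks oxidative degradation of the electron-rich rings. The fallback takes the slowest site out of the oxidation by carrying the ring A para oxygen as a benzyl ether. It sets out from 10, which has the substitution pattern of an AB unit with a benzyloxy group on ring A C4, and from 2. Fluoride displacement (Cs2CO3, DMSO) should give 4-{4-[4-(benzyloxy)-2,6-dimethoxyphenoxy]-2,6-dimethoxyphenoxy}-3-iodo-2,6-dimethoxybenzaldehyde F1. Copper coupling with 12 under the conditions of step 9 should give the hexamer dialdehyde 4-{4-[4-(benzyloxy)-2,6-dimethoxyphenoxy]-2,6-dimethoxyphenoxy}-3-{4-[4-(4-formyl-3,5-dimethoxyphenoxy)-3,5-dimethoxyphenoxy]-3,5-dimethoxyphenoxy}-2,6-dimethoxybenzaldehyde F2. A double Dakin oxidation of its two 2,6-dimethoxybenzaldehyde sites (mCPBA, then methanolysis) should give the diphenol 4-{4-[4-(benzyloxy)-2,6-dimethoxyphenoxy]-2,6-dimethoxyphenoxy}-3-{4-[4-(4-hydroxy-3,5-dimethoxyphenoxy)-3,5-dimethoxyphenoxy]-3,5-dimethoxyphenoxy}-2,6-dimethoxyphenol F3. Hydrogenolysis of F3 (H2, Pd/C), now with no aldehyde present, comes back to the route at 15.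

Step 9. The most likely failure is slow oxidative addition of copper at an iodide flanked by a methoxy and an aryloxy group. Protodeiodination and exchange of aryloxide at the formyl-activated ether carbons could then take over. The fallback changes the order of bond formation by masking the ring C formyl group. It sets out from 2. Acetalisation (ethylene glycol, TsOH, toluene, water removal) should give 2-(4-fluoro-3-iodo-2,6-dimethoxyphenyl)-1,3-dioxolane F4, whose fluoride is no longer activated and whose iodide is flanked only by methoxy and fluorine. Copper coupling of F4 with 12 should give 4-[4-(4-{[3-(1,3-dioxolan-2-yl)-6-fluoro-2,4-dimethoxyphenyl]oxy}-2,6-dimethoxyphenoxy)-2,6-dimethoxyphenoxy]-2,6-dimethoxybenzaldehyde F5. Brief treatment with dilute aqueous acid in THF should release 4-fluoro-3-{4-[4-(4-formyl-3,5-dimethoxyphenoxy)-3,5-dimethoxyphenoxy]-3,5-dimethoxyphenoxy}-2,6-dimethoxybenzaldehyde F6. Fluoride displacement by the phenoxide of 5 (Cs2CO3, DMSO) comes back to the route at 13.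

Step 2. The most likely failure is oxidation of the electron-rich hydroquinone to its quinone by traces of oxygen in the basic copper medium, together with some double arylation. The fallback masks the flanked oxygen and uses a mono-phenol. It sets out from 4 and from commercially available 4-hydroxy-3,5-dimethoxybenzaldehyde (syringaldehyde) F7. Benzylation (BnBr, K2CO3) should give 4-(benzyloxy)-3,5-dimethoxybenzaldehyde F8, and Dakin oxidation (mCPBA, then methanolysis) should give 4-(benzyloxy)-3,5-dimethoxyphenol F9. Copper coupling of F9 with 4 under the conditions of step 2 should give 4-[4-(benzyloxy)-3,5-dimethoxyphenoxy]-3,5-dimethoxybenzaldehyde F10. Hydrogenolysis (H2, Pd/C, EtOAc) comes back to the route at 5.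

Step 4. The most likely failure is alkylation at the flanked oxygen or at both oxygens, giving mixtures that are hard to separate. The fallback fixes the regiochemistry by construction and sets out from 1. Displacement of fluoride by benzyl alcohol (Cs2CO3, DMSO, 80 °C) should give 4-(benzyloxy)-2,6-dimethoxybenzaldehyde F11. Dakin oxidation (mCPBA, then methanolysis) comes back to the route at 7.

Step 11. The most likely failure is incomplete cleavage, because boron phenoxide aggregates precipitate before all twelve ethers have reacted, and oxidative loss of the free polyphenol during aqueous work-up and chromatography. The fallback isolates the product through a stable derivative and sets out from 15. The crude product after BBr3 is acetylated at once (Ac2O, pyridine) to the pentadecaacetate 5-[4-(2,4,6-triacetoxyphenoxy)-2,6-diacetoxyphenoxy]-4-{4-[4-(3,4,5-triacetoxyphenoxy)-3,5-diacetoxyphenoxy]-3,5-diacetoxyphenoxy}benzene-1,2,3-triyl triacetate F12, which can be purified on silica and freed from under-cleaved material. Transesterification (NaOMe cat., degassed MeOH, Ar, then acidic resin) comes back to the route at 16.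

## Further compounds

F1 | step 10 | 4-{4-[4-(benzyloxy)-2,6-dimethoxyphenoxy]-2,6-dimethoxyphenoxy}-3-iodo-2,6-dimethoxybenzaldehyde | O=Cc1c(OC)cc(Oc2c(OC)cc(Oc3c(OC)cc(OCc4ccccc4)cc3OC)cc2OC)c(I)c1OC
F2 | step 10 | 4-{4-[4-(benzyloxy)-2,6-dimethoxyphenoxy]-2,6-dimethoxyphenoxy}-3-{4-[4-(4-formyl-3,5-dimethoxyphenoxy)-3,5-dimethoxyphenoxy]-3,5-dimethoxyphenoxy}-2,6-dimethoxybenzaldehyde | O=Cc1c(OC)cc(Oc2c(OC)cc(Oc3c(OC)cc(OCc4ccccc4)cc3OC)cc2OC)c(Oc2cc(OC)c(Oc3cc(OC)c(Oc4cc(OC)c(C=O)c(OC)c4)c(OC)c3)c(OC)c2)c1OC
F3 | step 10 | 4-{4-[4-(benzyloxy)-2,6-dimethoxyphenoxy]-2,6-dimethoxyphenoxy}-3-{4-[4-(4-hydroxy-3,5-dimethoxyphenoxy)-3,5-dimethoxyphenoxy]-3,5-dimethoxyphenoxy}-2,6-dimethoxyphenol | Oc1c(OC)cc(Oc2c(OC)cc(Oc3c(OC)cc(OCc4ccccc4)cc3OC)cc2OC)c(Oc2cc(OC)c(Oc3cc(OC)c(Oc4cc(OC)c(O)c(OC)c4)c(OC)c3)c(OC)c2)c1OC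
F4 | step 9 | 2-(4-fluoro-3-iodo-2,6-dimethoxyphenyl)-1,3-dioxolane | COc1cc(F)c(I)c(OC)c1C1OCCO1
F5 | step 9 | 4-[4-(4-{[3-(1,3-dioxolan-2-yl)-6-fluoro-2,4-dimethoxyphenyl]oxy}-2,6-dimethoxyphenoxy)-2,6-dimethoxyphenoxy]-2,6-dimethoxybenzaldehyde | O=Cc1c(OC)cc(Oc2c(OC)cc(Oc3c(OC)cc(Oc4c(F)cc(OC)c(C5OCCO5)c4OC)cc3OC)cc2OC)cc1OC
F6 | step 9 | 4-fluoro-3-{4-[4-(4-formyl-3,5-dimethoxyphenoxy)-3,5-dimethoxyphenoxy]-3,5-dimethoxyphenoxy}-2,6-dimethoxybenzaldehyde | O=Cc1c(OC)cc(Oc2c(OC)cc(Oc3c(OC)cc(Oc4c(F)cc(OC)c(C=O)c4OC)cc3OC)cc2OC)cc1OC
F7 | step 2 | 4-hydroxy-3,5-dimethoxybenzaldehyde (syringaldehyde, purchased) | COc1cc(C=O)cc(OC)c1O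
F8 | step 2 | 4-(benzyloxy)-3,5-dimethoxybenzaldehyde | COc1cc(C=O)cc(OC)c1OCc1ccccc1
F9 | step 2 | 4-(benzyloxy)-3,5-dimethoxyphenol | COc1cc(O)cc(OC)c1OCc1ccccc1
F10 | step 2 | 4-[4-(benzyloxy)-3,5-dimethoxyphenoxy]-3,5-dimethoxybenzaldehyde | O=Cc1cc(OC)c(Oc2cc(OC)c(OCc3ccccc3)c(OC)c2)c(OC)c1
F11 | step 4 | 4-(benzyloxy)-2,6-dimethoxybenzaldehyde | COc1cc(OCc2ccccc2)cc(OC)c1C=O
F12 | step 11 | 5-[4-(2,4,6-triacetoxyphenoxy)-2,6-diacetoxyphenoxy]-4-{4-[4-(3,4,5-triacetoxyphenoxy)-3,5-diacetoxyphenoxy]-3,5-diacetoxyphenoxy}benzene-1,2,3-triyl triacetate | CC(=O)Oc1cc(OC(C)=O)c(Oc2cc(OC(C)=O)c(Oc3cc(OC(C)=O)c(OC(C)=O)c(OC(C)=O)c3Oc3cc(OC(C)=O)c(Oc4cc(OC(C)=O)c(Oc5cc(OC(C)=O)c(OC(C)=O)c(OC(C)=O)c5)c(OC(C)=O)c4)c(OC(C)=O)c3)c(OC(C)=O)c2)c(OC(C)=O)c1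
A1 | alternative 1 | 4-(tert-butyldimethylsilyloxy)-2,3-dimethoxy-4-{1-[2,6-dimethoxy-4-(2,4,6-trimethoxyphenoxy)phenoxy]ethenyl}cyclobut-2-en-1-one | C=C(Oc1c(OC)cc(Oc2c(OC)cc(OC)cc2OC)cc1OC)C1(O[Si](C)(C)C(C)(C)C)C(=O)C(OC)=C1OC
A2 | alternative 1 | 4-(tert-butyldimethylsilyloxy)-2,3-dimethoxy-5-[2,6-dimethoxy-4-(2,4,6-trimethoxyphenoxy)phenoxy]phenol | COc1cc(OC)c(Oc2cc(OC)c(Oc3cc(O)c(OC)c(OC)c3O[Si](C)(C)C(C)(C)C)c(OC)c2)c(OC)c1
A3 | alternative 2 | dimethyl 2-(aryloxy)propanedioate of the permethylated BCDEF pentamer | COC(=O)C(Oc1cc(OC)c(Oc2cc(OC)c(OC)c(OC)c2Oc2cc(OC)c(Oc3cc(OC)c(Oc4cc(OC)c(OC)c(OC)c4)c(OC)c3)c(OC)c2)c(OC)c1)C(=O)OC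
A4 | alternative 2 | dimethyl 3-oxopentanedioate | COC(=O)CC(=O)CC(=O)OC
A5 | alternative 2 | dimethyl 2,4,6-trihydroxy-5-(permethylated BCDEF aryloxy)benzene-1,3-dicarboxylate | COC(=O)c1c(O)c(C(=O)OC)c(O)c(Oc2cc(OC)c(Oc3cc(OC)c(OC)c(OC)c3Oc3cc(OC)c(Oc4cc(OC)c(Oc5cc(OC)c(OC)c(OC)c5)c(OC)c4)c(OC)c3)c(OC)c2)c1O
A6 | alternative 3 | 2,6-dimethoxy-4-(2,4,6-trimethoxyphenoxy)phenol | COc1cc(OC)c(Oc2cc(OC)c(O)c(OC)c2)c(OC)c1
A7 | alternative 3 | 3,4,5-trimethoxy-2-(trimethylsilyl)phenyl trifluoromethanesulfonate | COc1cc(OS(=O)(=O)C(F)(F)F)c([Si](C)(C)C)c(OC)c1OC
A8 | alternative 3 | 3,4,5-trimethoxybenzyne (1,2-didehydro-3,4,5-trimethoxybenzene) | COC1=CC#CC(OC)=C1OC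
A9 | alternative 3 | 1,1,1,2,2,3,3,4,4-nonafluoro-4-iodobutane | FC(F)(F)C(F)(F)C(F)(F)C(F)(F)I
A10 | alternative 3 | 1-[2,6-dimethoxy-4-(2,4,6-trimethoxyphenoxy)phenoxy]-2-iodo-3,4,5-trimethoxybenzene | COc1cc(OC)c(Oc2cc(OC)c(Oc3cc(OC)c(OC)c(OC)c3I)c(OC)c2)c(OC)c1
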